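## The problem

Target 5 is (1R,3S)-1,3-bis(2,4,5-trimethoxyphenyl)butan-1-ol: an open four-carbon chain whose only rings are two identical 2,4,5-trimethoxyphenyl groups, one on the carbinol carbon C1 and one on C3, which also carries the methyl group C4. The constitution is simple; the difficulty is stereochemical. C1 and C3 are benzylic stereocentres in a 1,3-relationship across the C2 methylene of a freely rotating chain; drawn as the zigzag Ar–C1–C2–C3–Ar, OH and CH3 lie on the same side (1,3-syn). No ring and no chelating group lies between them, so neither centre can be expected to control the other, and each has to be set by a reagent or catalyst. Both centres sit next to an ortho-methoxy-substituted, very electron-rich ring, which hinders C–C bond formation there and makes the matching aryl nucleophiles (easily protodemetalated) and Michael acceptors (deactivated) poor partners. The C1 hydroxyl is benzylic to a ring with ortho- and para-methoxy donors, so even weak acid ionizes it, with epimerization, elimination or Friedel–Crafts closure onto the second ring; C1 must therefore be made last and without acid. C3 has no neighbouring functional group in the target and cannot be corrected once made. The feature the plan exploits is that the two aryl groups are the same and the chain is two aryl–C2 units joined head to tail, C1(O)–C2 from one and C3–C4H3 from the other: this is the skeleton of the self-aldol (dypnone-type) condensation product of the acetophenone 1, in which both stereocentres of 5 appear as trigonal carbons (C1=O and C3=C2).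

## Retrosynthesis

**5 ⇒ 4.** The C1–H bond is cut (H2 removed from the carbinol), which leads back to the (S)-ketone 4. The neighbouring cuts, C1–aryl or C1–C2, would make the carbinol by C–C bond formation next to a hindered ring, with no substrate control and a need for an asymmetric carbonyl addition. Hydrogen addition to an aryl ketone is milder and can be run in basic medium. Ketone 4 has one stereocentre less and is not acid-sensitive. The forward reaction must be catalyst-controlled for (R) at C1, override the remote C3 centre, and avoid acid throughout.

**4 ⇒ 3.** The C3–H and C2–H bonds are cut, which restores the C2=C3 double bond of the (E)-enone 3. The neighbouring cuts at C3 (C3–aryl, C3–CH3) would create the hindered benzylic centre by conjugate addition with an electron-rich, ortho-substituted partner. Hydrogenation of a trisubstituted aryl alkene only requires face selection on a flat substrate. Reducing C=O before C=C was weighed and set aside: it would place a hydroxyl on a carbon that is both allylic and trimethoxybenzylic and therefore very easily ionized. A hydroxyl-directed hydrogenation of that (E)-alkene would also, by allylic 1,3-strain, deliver hydrogen to the face that leads to the 1,3-anti series. Enone 3 is achiral, planar and conjugated, and should be crystalline. The forward reaction needs C=C over C=O chemoselectivity and a geometrically pure (E)-alkene, because the hydrogenation is stereospecific.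

**3 ⇒ 1 + 1 (via 2).** The C2=C3 bond is cut by a retro-aldol condensation, and both halves become the same commercial ketone 1. This repeats the head-to-tail union of two aryl–C2 units that a biogenesis from a vinylarene would use, with the same polarity (terminal carbon as nucleophile, benzylic carbon as electrophile), but at the carbonyl oxidation level. A crossed aldol or olefination would need two different partners where the symmetry of the target offers one. The precursor is one achiral compound with nine heavy atoms fewer than half of the product. The forward reaction needs only to overcome the unfavourable ketone–ketone aldol equilibrium, to stop at the dimer and to give the (E)-alkene.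

## Roads not taken

**Alternative 1:** the most obvious cut, C3–aryl. The forward key step is a rhodium/BINAP-catalysed asymmetric 1,4-addition (Hayashi–Miyaura) of (2,4,5-trimethoxyphenyl)boronic acid A2 to (E)-1-(2,4,5-trimethoxyphenyl)but-2-en-1-one A1, which gives 4; the ketone is then reduced as in the chosen route. It needs two different building blocks, and A1 must first be prepared and is prone to polymerization. A2 is ortho-substituted and electron-rich, so protodeboronation competes under the aqueous basic conditions and a large excess would be consumed. The hindered C3 centre is made by C–C bond formation rather than by addition of H2. The chosen plan is no longer, uses one commercial compound twice, and forms only water beside the product.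

**Alternative 2:** cut C2–C3 at the alkene oxidation level, the literal biomimetic route. Acid-mediated head-to-tail dimerization of 1-ethenyl-2,4,5-trimethoxybenzene A3 with capture of the C1 cation by water would give the constitution of 5 in one step. Both centres arise from open benzylic cations with no facial control, so a stereorandom mixture is expected. The C1 cation is also trapped by the neighbouring ring to give the indane A4 or loses a proton, and 5 re-ionizes under the acid that forms it. The chosen plan keeps the same bond and polarity but passes through a stable enone whose stereocentres are set afterwards under catalyst control.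

**Alternative 3:** cut C1–aryl. The aryllithium from 1-bromo-2,4,5-trimethoxybenzene A6 would add to (S)-3-(2,4,5-trimethoxyphenyl)butanal A5. 1,3-Induction from a β-centre that carries only aryl, methyl and hydrogen is negligible, so a near-equal mixture at C1 is expected unless a catalytic asymmetric arylation of an enolizable aliphatic aldehyde with a hindered aryl nucleophile is developed. A5 itself needs several steps, one of them asymmetric, so the C3 problem is only moved. The chosen plan sets C1 by a ketone hydrogenation with strong precedent and reaches 5 in fewer steps.

Key step: step 1

Assumption: the sense of induction in step 2 is taken from the behaviour of this catalyst class with (E)-β-methyl-substituted aryl alkenes; the ligand is written as (R) and is exchanged for its antipode, with nothing else altered, should the first run show the opposite sense.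

## Steps

**Step 1**
Reactants: 1 1-(2,4,5-trimethoxyphenyl)ethan-1-one (two molecules; both halves of the product)
Product: 3 (E)-1,3-bis(2,4,5-trimethoxyphenyl)but-2-en-1-one, via aldol adduct 2 (not isolated)
Conditions: Al(O-t-Bu)3 (0.6 equiv per 1), xylene, 135 °C, t-BuOH distilled off; aqueous work-up, recrystallization
Reagents that add atoms: none
Why: The step is the aluminium tert-butoxide self-condensation of an aryl methyl ketone, the classical dypnone synthesis, applied to a ring-substituted acetophenone. Ligand exchange gives the aluminium enolate of one molecule of 1 (its CH3 is the only enolizable position), which adds through a closed six-membered transition state to the aluminium-bound carbonyl of a second molecule to give the aldolate of 2; the 2-methoxy group can assist by chelating aluminium. E1cB loss of the aluminium-bound oxygen gives the conjugated enone, and the water equivalent is taken up by Al–O-t-Bu while t-BuOH distils, which pulls the unfavourable ketone–ketone aldol equilibrium forward. No ring is closed. No stereocentre survives the step: the tertiary carbinol centre of 2 is racemic and is erased on dehydration, and the only stereochemical element of 3, the C2=C3 geometry, is set under thermodynamic control in favour of the (E)-isomer, in which aryl and aroyl are trans and only the small methyl is cis to the carbonyl. The head-to-tail constitution needs no control, because each monomer has one nucleophilic carbon (CH3) and one electrophilic carbon (C=O), so C1/C2 come from one molecule and C3/C4 from the other. The selectivity needed is to stop at the dimer, and the substrate secures it: the carbonyl of 3 is vinylogously deactivated by the electron-rich β-aryl group and ortho-hindered, hence less electrophilic than that of 1, and the non-protic aluminium alkoxide does not promote acid-type cyclotrimerization. The result is an achiral enone in which both future stereocentres are trigonal carbons, each addressable by its own hydrogenation catalyst.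

**Step 2**
Reactants: 3 (E)-1,3-bis(2,4,5-trimethoxyphenyl)but-2-en-1-one
Product: 4 (S)-1,3-bis(2,4,5-trimethoxyphenyl)butan-1-one
Conditions: [Ir(cod){(R)-tBu-PHOX}]BArF (1 mol %), H2 (50 bar), CH2Cl2, rt; filtration through silica
Reagents that add atoms: none
Why: Iridium–phosphinooxazoline-catalysed asymmetric hydrogenation of a trisubstituted, aryl-conjugated C=C, a reaction type established for (E)-β-methylchalcones, in which the cationic iridium hydride leaves the aryl ketone untouched. H2 adds syn to one face of the geometrically pure (E)-alkene under catalyst control, which sets C3 as (S).

**Step 3**
Reactants: 4 (S)-1,3-bis(2,4,5-trimethoxyphenyl)butan-1-one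
Product: 5 (1R,3S)-1,3-bis(2,4,5-trimethoxyphenyl)butan-1-ol
Conditions: trans-RuCl2[(S)-xylbinap][(S)-daipen] (0.5 mol %), t-BuOK (5 mol %), H2 (10 bar), i-PrOH, 30 °C; neutral work-up, chromatography on Et3N-deactivated silica
Reagents that add atoms: none
Why: Noyori asymmetric hydrogenation of an aryl alkyl ketone by the outer-sphere Ru–H/N–H mechanism; the (S)-XylBINAP/(S)-DAIPEN catalyst gives (R)-1-arylalkanols and should override the negligible 1,3-induction from C3. The basic, acid-free medium protects the ionizable trimethoxybenzylic alcohol, and because both centres are catalyst-set, the minor enantiomer of 4 should end up mainly in the separable 1,3-anti diastereomer.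

## Compound list

1 | 1-(2,4,5-trimethoxyphenyl)ethan-1-one | CC(=O)c1cc(OC)c(OC)cc1OC | starting material
2 | 3-hydroxy-1,3-bis(2,4,5-trimethoxyphenyl)butan-1-one (racemic; present in the flask as its aluminium alkoxide) | COc1cc(OC)c(C(=O)CC(C)(O)c2cc(OC)c(OC)cc2OC)cc1OC | intermediate
3 | (E)-1,3-bis(2,4,5-trimethoxyphenyl)but-2-en-1-one | C/C(=C\C(=O)c1cc(OC)c(OC)cc1OC)c1cc(OC)c(OC)cc1OC | intermediate
4 | (S)-1,3-bis(2,4,5-trimethoxyphenyl)butan-1-one | COc1cc(OC)c(C(=O)C[C@H](C)c2cc(OC)c(OC)cc2OC)cc1OC | intermediate
5 | (1R,3S)-1,3-bis(2,4,5-trimethoxyphenyl)butan-1-ol | COc1cc(OC)c([C@H](O)C[C@H](C)c2cc(OC)c(OC)cc2OC)cc1OC | target

## Step count and risks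

Total step count: 3. Longest linear sequence: 3 steps from commercial 1.

**Step 1 (key step).** The most likely failure is sluggish or incomplete self-condensation, because the carbonyl of 1 is deactivated by three methoxy donors and shielded by the ortho-methoxy group, and the ketone–ketone aldol equilibrium lies on the monomer side. Incomplete equilibration to the (E)-isomer, or deconjugation of the double bond, would also matter, since step 2 is stereospecific.
Fallback, from 1 back to 3: part of 1 is converted into its silyl enol ether, trimethyl{[1-(2,4,5-trimethoxyphenyl)ethenyl]oxy}silane F1 (TMSOTf, Et3N, CH2Cl2, 0 °C). F1 is added in a Mukaiyama aldol reaction to a second portion of 1 activated by TiCl4 (CH2Cl2, −78 °C). This gives the aldol 2 as an isolated compound under kinetic control, independent of the aldol equilibrium. Dehydration of its tertiary benzylic hydroxyl (cat. p-TsOH, toluene, or MsCl/Et3N then DBU) with base equilibration then gives (E)-3.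

**Step 2.** Low conversion or poor facial selectivity may result, because the ortho-methoxy group twists the C3 aryl ring out of the alkene plane and can coordinate the cationic iridium centre. Any (Z)-isomer carried over from step 1 would be hydrogenated to the opposite enantiomer. The sense of induction also rests on the stated assumption.
Fallback, from 1 back to 4, making C3 by C–C instead of C–H bond formation: Claisen–Schmidt condensation of 1 with commercial 2,4,5-trimethoxybenzaldehyde (KOH, EtOH, rt) gives the chalcone (E)-1,3-bis(2,4,5-trimethoxyphenyl)prop-2-en-1-one F2. Copper-catalysed asymmetric conjugate addition of MeMgBr (CuBr·SMe2, a ferrocenyl diphosphine of the appropriate hand, t-BuOMe, −75 °C) then introduces C4 and sets C3, which gives 4.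

**Step 3.** Hydrogenation may be slow because the carbonyl is electron-rich, ortho-substituted and able to chelate. Facial selectivity may be insufficient if the catalyst and the C3 centre are mismatched. The product may also ionize at C1 on contact with acid during work-up or on untreated silica.
Fallback, from 4 back to 5, by separation and recycling rather than asymmetric catalysis: NaBH4 (MeOH, 0 °C) reduces 4 without facial control to 5 and its C1 epimer, (1S,3S)-1,3-bis(2,4,5-trimethoxyphenyl)butan-1-ol F3. The two are diastereomers and are separated by chromatography on base-washed silica or by crystallization. F3 is oxidized back to 4 (MnO2, CH2Cl2, or Dess–Martin periodinane/NaHCO3) and reduced again, so the material converges on 5.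

## Further compounds

F1 | step 1 | trimethyl{[1-(2,4,5-trimethoxyphenyl)ethenyl]oxy}silane | C=C(O[Si](C)(C)C)c1cc(OC)c(OC)cc1OC
F2 | step 2 | (E)-1,3-bis(2,4,5-trimethoxyphenyl)prop-2-en-1-one | COc1cc(OC)c(/C=C/C(=O)c2cc(OC)c(OC)cc2OC)cc1OC
F3 | step 3 | (1S,3S)-1,3-bis(2,4,5-trimethoxyphenyl)butan-1-ol | COc1cc(OC)c([C@@H](O)C[C@H](C)c2cc(OC)c(OC)cc2OC)cc1OC
A1 | alternative 1 | (E)-1-(2,4,5-trimethoxyphenyl)but-2-en-1-one | C/C=C/C(=O)c1cc(OC)c(OC)cc1OC
A2 | alternative 1 | (2,4,5-trimethoxyphenyl)boronic acid | COc1cc(OC)c(B(O)O)cc1OC
A3 | alternative 2 | 1-ethenyl-2,4,5-trimethoxybenzene | C=Cc1cc(OC)c(OC)cc1OC
A4 | alternative 2 | 4,5,7-trimethoxy-1-methyl-3-(2,4,5-trimethoxyphenyl)-2,3-dihydro-1H-indene (mixture of stereoisomers) | CC1CC(c2cc(OC)c(OC)cc2OC)c2c(OC)c(OC)cc(OC)c21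
A5 | alternative 3 | (S)-3-(2,4,5-trimethoxyphenyl)butanal | O=CC[C@H](C)c1cc(OC)c(OC)cc1OC
A6 | alternative 3 | 1-bromo-2,4,5-trimethoxybenzene | COc1cc(OC)c(Br)cc1OC
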